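**Plan**
- Retrosynthesis: cut both C10=C11 bonds (two-fold Horner–Wadsworth–Emmons of a C12 bis-phosphonate with two C14 retro-trienals), then C7–C8 (Heck reaction of a dienyl triflate with methacrolein), then C3–C4 and C1–C6 of the ring in one annulation.
- Enabling feature: in each ring the methyl-bearing C5 lies between C4 and C6, and the gem-dimethyl C1 and the oxygenated C3 are 1,3-related through C2. Ring plus C7 is therefore the union of the symmetric 1,3-bis-nucleophile of 3-methylglutaconate (C4–C5–C6, ester = C7) with the β-carbon/acyl bis-electrophile of 3-methylbut-2-enoate (C1–C2–C3).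
- Forward: a Michael–Dieckmann [3+3] annulation makes the carbocycle; the activating C4 ester leaves by decarboxylation; the C3 ketone is reduced; the exocyclic C6=C7 bond is fixed as an (E)-dienyl triflate; C7–C8 and then the two C10=C11 bonds are joined on a C12 centre built from glyoxal; the silyl ethers go last.
- Stereochemistry: C3 and C3' (S) from (R)-CBS reduction of the ring enone, used on both halves so that the coupling should upgrade enantiopurity (meso isomer separable). 6E comes from the separated triflate and a stereoretentive Heck step, 8E from the Heck step, 10E and the central E bonds from E-selective phosphonate olefinations.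

Key step: step 1

Assumption: commercial 1 is an E/Z mixture (both isomers give the same delocalised anion), commercial 14 is taken as its (2E) isomer, and 13 is used as monomer freshly released from its commercial trimer dihydrate.

**Step 1**
Reactants: 1 dimethyl 3-methylpent-2-enedioate (dimethyl 3-methylglutaconate); 2 methyl 3-methylbut-2-enoate
Product: 4 dimethyl 2,6,6-trimethyl-4-oxocyclohex-2-ene-1,3-dicarboxylate (racemic), via Michael adduct triester 3 (not isolated)
Conditions: NaOMe (1.1 equiv), 2 (3 equiv), MeOH, reflux; then aq HCl to pH 3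
Reagents that add atoms: none
Why: Methoxide generates the delocalised, symmetric anion of 1, which adds through either (equivalent) terminus to the β-carbon of 2 and forges C6–C1 (adduct 3); re-deprotonation of 3 at the doubly activated C6–H gives an anion whose free terminus C4 attacks the saturated ester carbonyl, expels methoxide and forges C3–C4, the sequence ending at the stabilised enolate of β-keto ester 4. The closest known reaction type is the Vorländer Michael–Claisen synthesis of cyclohexane-1,3-diones from β-dicarbonyl donors and enoates (dimedone, dihydroorsellinate), run here with a vinylogous malonate as donor. The ring closes in a 6-(enolexo)-exo-trig acyl substitution. The only new stereocentre (ring C1 bearing CO2Me, the later C6) forms without control as a racemate, which is harmless because this carbon becomes sp2 in step 6. The step needs regiocontrol in both bond formations: the symmetry of the glutaconate anion removes the α/γ question in the Michael step, and afterwards only the glutaconate-type anion (far more acidic than the CH2CO2Me site) is populated and only its C4 terminus can reach the ester carbonyl through a six-membered transition state. Reversible methoxide addition to 2, 1,2-attack on 2 and self-condensation of 1 should be countered by the excess of 2 and by the thermodynamic sink of the product enolate.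

**Step 2**
Reactants: 4 dimethyl 2,6,6-trimethyl-4-oxocyclohex-2-ene-1,3-dicarboxylate
Product: 6 methyl 2,6,6-trimethyl-4-oxocyclohex-2-ene-1-carboxylate (racemic), via keto acid 5 (not isolated)
Conditions: H2O (3 equiv), DMSO, 150 °C, no added salt
Reagents that add atoms: none
Why: Thermal dealkoxycarbonylation: only the C3 ester is a β-keto ester, whose enol can lose methanol to an acylketene that water converts into β-keto acid 5, which decarboxylates; the C1 ester (γ to the ketone, beside a quaternary carbon, no halide present for demethylation) should survive, and the C2=C3 enone is the stable tautomer.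

**Step 3**
Reactants: 6 methyl 2,6,6-trimethyl-4-oxocyclohex-2-ene-1-carboxylate
Product: 7 methyl (4S)-4-hydroxy-2,6,6-trimethylcyclohex-2-ene-1-carboxylate (both C1 epimers)
Conditions: (R)-2-methyl-CBS-oxazaborolidine (15 mol%), catecholborane (1.5 equiv), toluene, −78 °C; then aq NaOH work-up
Reagents that add atoms: none
Why: Corey–Bakshi–Shibata reduction: the catalyst should bind the ketone with its alkenyl flank as the large group and the CH2 flank as the small one, so the (R)-catalyst delivers hydride to the face that gives the (S)-carbinol regardless of the remote racemic C1 centre; catecholborane at low temperature avoids hydroboration of the alkene.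

**Step 4**
Reactants: 7 methyl (4S)-4-hydroxy-2,6,6-trimethylcyclohex-2-ene-1-carboxylate
Product: 8 methyl (4S)-4-{[tert-butyl(dimethyl)silyl]oxy}-2,6,6-trimethylcyclohex-2-ene-1-carboxylate
Conditions: TBSCl (1.3 equiv), imidazole (2.5 equiv), DMF, rt
Reagents that add atoms: tert-butyldimethylsilyl chloride, CC(C)(C)[Si](C)(C)Cl
Why: Standard silylation of a secondary allylic alcohol, needed to mask the hydroxyl during reduction, enolate triflation and the basic olefinations.

**Step 5**
Reactants: 8 methyl (4S)-4-{[tert-butyl(dimethyl)silyl]oxy}-2,6,6-trimethylcyclohex-2-ene-1-carboxylate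
Product: 9 (4S)-4-{[tert-butyl(dimethyl)silyl]oxy}-2,6,6-trimethylcyclohex-2-ene-1-carbaldehyde (both C1 epimers)
Conditions: i-Bu2AlH (1.15 equiv), CH2Cl2, −78 °C; MeOH quench; aq potassium sodium tartrate (KNaC4H4O6)
Reagents that add atoms: none
Why: Partial reduction of a hindered ester: the aluminium hemiacetal should persist at −78 °C and release the aldehyde only on work-up, and the neutral tartrate work-up avoids conjugation of the ring alkene and loss of silanol.

**Step 6**
Reactants: 9 (4S)-4-{[tert-butyl(dimethyl)silyl]oxy}-2,6,6-trimethylcyclohex-2-ene-1-carbaldehyde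
Product: 10 [(1E,4S)-4-{[tert-butyl(dimethyl)silyl]oxy}-2,6,6-trimethylcyclohex-2-en-1-ylidene]methyl trifluoromethanesulfonate
Conditions: KN(SiMe3)2 (1.1 equiv), THF, −78 °C, 10 min; PhNTf2 (1.15 equiv), −78 to 0 °C; chromatography on Et3N-washed silica to isolate the E isomer
Reagents that add atoms: N-phenylbis(trifluoromethanesulfonimide), O=S(=O)(N(c1ccccc1)S(=O)(=O)C(F)(F)F)C(F)(F)F
Why: Enolate O-triflation of an α-branched aldehyde: removal of the only α-hydrogen (ring C1–H, which erases the racemic centre) gives a dienolate that is sulfonylated at oxygen to the retro-type dienyl triflate; the short enolate lifetime at −78 °C should limit vinylogous β-elimination of the silyloxy group, and the E isomer (triflate on the side of the gem-dimethyl carbon) is separated from the Z isomer.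

**Step 7**
Reactants: 10 [(1E,4S)-4-{[tert-butyl(dimethyl)silyl]oxy}-2,6,6-trimethylcyclohex-2-en-1-ylidene]methyl trifluoromethanesulfonate; 11 2-methylprop-2-enal (methacrolein)
Product: 12 (2E)-4-[(1E,4S)-4-{[tert-butyl(dimethyl)silyl]oxy}-2,6,6-trimethylcyclohex-2-en-1-ylidene]-2-methylbut-2-enal
Conditions: 11 (3 equiv), Pd(OAc)2 (5 mol%), PPh3 (10 mol%), Et3N (2 equiv), DMF, 60 °C, dark
Reagents that add atoms: none
Why: Heck reaction: oxidative addition of the vinyl triflate to zerovalent palladium with retention, syn-insertion at the unsubstituted terminus of the enal and syn β-hydride elimination from the CH2 group should give the conjugated (E)-2-methyl enal, forming C7–C8 and the 8E bond.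

**Step 8**
Reactants: 13 glyoxal (ethanedial); 14 ethyl (2E)-4-(diethoxyphosphoryl)-3-methylbut-2-enoate
Product: 16 diethyl (2E,4E,6E,8E)-3,8-dimethyldeca-2,4,6,8-tetraenedioate, via aldehyde ester 15 (not isolated)
Conditions: 14 (2.1 equiv), KOt-Bu (2.1 equiv), THF, −30 °C; monomeric 13 in THF (released from its trimer dihydrate over P4O10), −78 °C to rt; crystallisation
Reagents that add atoms: none
Why: Two-fold Horner–Wadsworth–Emmons olefination: the vinylogous phosphonate anion reacts at the carbon α to phosphorus with each aldehyde group and eliminates to the (E)-alkene, carrying over the 2E geometry of 14; the all-E diester should crystallise free of minor Z isomers.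

**Step 9**
Reactants: 16 diethyl (2E,4E,6E,8E)-3,8-dimethyldeca-2,4,6,8-tetraenedioate
Product: 17 (2E,4E,6E,8E)-3,8-dimethyldeca-2,4,6,8-tetraene-1,10-diol
Conditions: i-Bu2AlH (4.4 equiv), CH2Cl2, −78 to 0 °C; aq potassium sodium tartrate (KNaC4H4O6)
Reagents that add atoms: none
Why: 1,2-Reduction of both conjugated esters to the allylic alcohols, which i-Bu2AlH does without touching the polyene.

**Step 10**
Reactants: 17 (2E,4E,6E,8E)-3,8-dimethyldeca-2,4,6,8-tetraene-1,10-diol
Product: 18 (2E,4E,6E,8E)-1,10-dibromo-3,8-dimethyldeca-2,4,6,8-tetraene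
Conditions: PBr3 (0.7 equiv), pyridine (cat.), Et2O, −20 °C, dark; used crude
Reagents that add atoms: phosphorus tribromide, BrP(Br)Br
Why: Substitution of the primary allylic alcohols through their phosphite esters, as practised for polyene diols; the primary, fully conjugated dibromide is the favoured allylic isomer.

**Step 11**
Reactants: 18 (2E,4E,6E,8E)-1,10-dibromo-3,8-dimethyldeca-2,4,6,8-tetraene
Product: 19 tetraethyl [(2E,4E,6E,8E)-3,8-dimethyldeca-2,4,6,8-tetraene-1,10-diyl]bis(phosphonate)
Conditions: P(OEt)3 (6 equiv, neat), 90 °C, EtBr distilled off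
Reagents that add atoms: triethyl phosphite, CCOP(OCC)OCC
Why: Michaelis–Arbuzov reaction of a primary allylic bromide, which proceeds at moderate temperature at the terminal carbon.

**Step 12**
Reactants: 19 tetraethyl [(2E,4E,6E,8E)-3,8-dimethyldeca-2,4,6,8-tetraene-1,10-diyl]bis(phosphonate); 12 (2E)-4-[(1E,4S)-4-{[tert-butyl(dimethyl)silyl]oxy}-2,6,6-trimethylcyclohex-2-en-1-ylidene]-2-methylbut-2-enal
Product: 21 (3S,3'S,6E,6'E)-3,3'-bis{[tert-butyl(dimethyl)silyl]oxy}-4',5'-didehydro-4,5'-retro-β,β-carotene (all-E), via C26 monophosphonate 20 (not isolated)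
Conditions: 19 (1 equiv), KOt-Bu (2.1 equiv), THF, −30 °C; 12 (2.1 equiv), −30 to 0 °C, argon, dark; chromatography, crystallisation
Reagents that add atoms: none
Why: Two-fold Horner–Wadsworth–Emmons olefination of an allylic bis-phosphonate with an enal, which reacts at the carbon α to phosphorus and should give the new C10=C11 bonds E; no iodine or light equilibration is needed, so the 6E geometry is kept, and the meso (3R,3'S) isomer from any minor enantiomer of 12 is removed here.

**Step 13**
Reactants: 21 (3S,3'S,6E,6'E)-3,3'-bis{[tert-butyl(dimethyl)silyl]oxy}-4',5'-didehydro-4,5'-retro-β,β-carotene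
Product: 22 (3S,3'S,6E,6'E)-4',5'-didehydro-4,5'-retro-β,β-carotene-3,3'-diol (all-E; eschscholtzxanthin)
Conditions: Bu4NF (4 equiv), AcOH (4 equiv), THF, 0 °C to rt, dark
Reagents that add atoms: none
Why: Fluoride desilylation buffered with acetic acid, which should avoid both strong acid (the allylic polyenyl alcohols ionise easily) and strong base, and leaves the C3 centres untouched.

**Compound list**
1 | dimethyl 3-methylpent-2-enedioate (dimethyl 3-methylglutaconate, E/Z mixture) | COC(=O)CC(C)=CC(=O)OC | starting material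
2 | methyl 3-methylbut-2-enoate | COC(=O)C=C(C)C | starting material
3 | dimethyl 4-(methoxycarbonyl)-3,5,5-trimethylhept-2-enedioate (Michael adduct, not isolated) | COC(=O)C=C(C)C(C(=O)OC)C(C)(C)CC(=O)OC | intermediate
4 | dimethyl 2,6,6-trimethyl-4-oxocyclohex-2-ene-1,3-dicarboxylate (racemic) | COC(=O)C1C(C)=C(C(=O)OC)C(=O)CC1(C)C | intermediate
5 | 3-(methoxycarbonyl)-2,4,4-trimethyl-6-oxocyclohex-1-ene-1-carboxylic acid (keto acid, not isolated) | COC(=O)C1C(C)=C(C(O)=O)C(=O)CC1(C)C | intermediate
6 | methyl 2,6,6-trimethyl-4-oxocyclohex-2-ene-1-carboxylate (racemic) | COC(=O)C1C(C)=CC(=O)CC1(C)C | intermediate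
7 | methyl (4S)-4-hydroxy-2,6,6-trimethylcyclohex-2-ene-1-carboxylate (C1 epimers) | COC(=O)C1C(C)=C[C@@H](O)CC1(C)C | intermediate
8 | methyl (4S)-4-{[tert-butyl(dimethyl)silyl]oxy}-2,6,6-trimethylcyclohex-2-ene-1-carboxylate (C1 epimers) | COC(=O)C1C(C)=C[C@@H](O[Si](C)(C)C(C)(C)C)CC1(C)C | intermediate
9 | (4S)-4-{[tert-butyl(dimethyl)silyl]oxy}-2,6,6-trimethylcyclohex-2-ene-1-carbaldehyde (C1 epimers) | O=CC1C(C)=C[C@@H](O[Si](C)(C)C(C)(C)C)CC1(C)C | intermediate
10 | [(1E,4S)-4-{[tert-butyl(dimethyl)silyl]oxy}-2,6,6-trimethylcyclohex-2-en-1-ylidene]methyl trifluoromethanesulfonate | CC1=C[C@@H](O[Si](C)(C)C(C)(C)C)CC(C)(C)\C1=C/OS(=O)(=O)C(F)(F)F | intermediate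
11 | 2-methylprop-2-enal (methacrolein) | CC(=C)C=O | starting material
12 | (2E)-4-[(1E,4S)-4-{[tert-butyl(dimethyl)silyl]oxy}-2,6,6-trimethylcyclohex-2-en-1-ylidene]-2-methylbut-2-enal | CC1=C[C@@H](O[Si](C)(C)C(C)(C)C)CC(C)(C)\C1=C/C=C(C)/C=O | intermediate
13 | glyoxal (ethanedial) | O=CC=O | starting material
14 | ethyl (2E)-4-(diethoxyphosphoryl)-3-methylbut-2-enoate | CCOC(=O)/C=C(\C)CP(=O)(OCC)OCC | starting material
15 | ethyl (2E,4E)-3-methyl-6-oxohexa-2,4-dienoate (aldehyde ester, not isolated) | CCOC(=O)/C=C(C)/C=C/C=O | intermediate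
16 | diethyl (2E,4E,6E,8E)-3,8-dimethyldeca-2,4,6,8-tetraenedioate | CCOC(=O)/C=C(C)/C=C/C=C/C(C)=C/C(=O)OCC | intermediate
17 | (2E,4E,6E,8E)-3,8-dimethyldeca-2,4,6,8-tetraene-1,10-diol | OC/C=C(C)/C=C/C=C/C(C)=C/CO | intermediate
18 | (2E,4E,6E,8E)-1,10-dibromo-3,8-dimethyldeca-2,4,6,8-tetraene | BrC/C=C(C)/C=C/C=C/C(C)=C/CBr | intermediate
19 | tetraethyl [(2E,4E,6E,8E)-3,8-dimethyldeca-2,4,6,8-tetraene-1,10-diyl]bis(phosphonate) | CCOP(=O)(OCC)C/C=C(C)/C=C/C=C/C(C)=C/CP(=O)(OCC)OCC | intermediate
20 | diethyl {(2E,4E,6E,8E,10E,12E)-14-[(1E,4S)-4-{[tert-butyl(dimethyl)silyl]oxy}-2,6,6-trimethylcyclohex-2-en-1-ylidene]-3,8,12-trimethyltetradeca-2,4,6,8,10,12-hexaen-1-yl}phosphonate (C26 monophosphonate, not isolated) | CC1=C[C@@H](O[Si](C)(C)C(C)(C)C)CC(C)(C)\C1=C/C=C(C)/C=C/C=C(C)/C=C/C=C/C(C)=C/CP(=O)(OCC)OCC | intermediate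
21 | (3S,3'S,6E,6'E)-3,3'-bis{[tert-butyl(dimethyl)silyl]oxy}-4',5'-didehydro-4,5'-retro-β,β-carotene (all-E) | CC1=C[C@@H](O[Si](C)(C)C(C)(C)C)CC(C)(C)\C1=C/C=C(C)/C=C/C=C(C)/C=C/C=C/C(C)=C/C=C/C(C)=C/C=C1/C(C)=C[C@@H](O[Si](C)(C)C(C)(C)C)CC1(C)C | intermediate
22 | (3S,3'S,6E,6'E)-4',5'-didehydro-4,5'-retro-β,β-carotene-3,3'-diol (all-E; eschscholtzxanthin) | CC1=C[C@@H](O)CC(C)(C)\C1=C/C=C(C)/C=C/C=C(C)/C=C/C=C/C(C)=C/C=C/C(C)=C/C=C1/C(C)=C[C@@H](O)CC1(C)C | target

**Count and risks**
Total: 13 steps. Longest linear sequence: 9 steps (steps 1–7, 12, 13).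

Step 1. The conjugate addition may stall at the fully substituted β-carbon of 2, so that self-condensation of 1 takes over. The fallback sets out from 1 and keeps the same annulation, but uses the far more electrophilic, commercial dimethyl 2-(propan-2-ylidene)malonate with NaOMe in MeOH. The Michael adduct tetramethyl 2,2,4-trimethylpent-4-ene-1,1,3,5-tetracarboxylate F1 should close in the same flask to trimethyl 2,6,6-trimethyl-4-oxocyclohex-2-ene-1,3,5-tricarboxylate F2. Heating F2 in wet DMSO at 150 °C should remove both β-keto ester groups and bring the route back at 6.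

Step 6. Control of the C6=C7 enolate geometry may be poor, or the geometry may erode, leaving too little E triflate. The fallback sets out from 9 and replaces kinetic control and separation by thermodynamic control one stage later. The unseparated triflates, including [(1Z,4S)-4-{[tert-butyl(dimethyl)silyl]oxy}-2,6,6-trimethylcyclohex-2-en-1-ylidene]methyl trifluoromethanesulfonate F3, are taken through the Heck coupling. The resulting trienals, including (2E)-4-[(1Z,4S)-4-{[tert-butyl(dimethyl)silyl]oxy}-2,6,6-trimethylcyclohex-2-en-1-ylidene]-2-methylbut-2-enal F4, are equilibrated with catalytic iodine under visible light in hexane and separated by chromatography. F4 is recycled through the same equilibration, and the route is rejoined at 12.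

Step 7. Methacrolein may polymerise, and palladium hydride species may scramble the dienyl geometry or reduce the triflate. The fallback sets out from 10 and uses a preformed organometallic instead: Stille coupling with the known (2E)-2-methyl-3-(tributylstannyl)prop-2-en-1-ol (Pd(PPh3)4, LiCl, THF, 60 °C) should give (2E)-4-[(1E,4S)-4-{[tert-butyl(dimethyl)silyl]oxy}-2,6,6-trimethylcyclohex-2-en-1-ylidene]-2-methylbut-2-en-1-ol F5. Oxidation of F5 with MnO2 in CH2Cl2 returns the route at 12.

**Further compounds**
F1 | step 1 | tetramethyl 2,2,4-trimethylpent-4-ene-1,1,3,5-tetracarboxylate | COC(=O)C=C(C)C(C(=O)OC)C(C)(C)C(C(=O)OC)C(=O)OC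
F2 | step 1 | trimethyl 2,6,6-trimethyl-4-oxocyclohex-2-ene-1,3,5-tricarboxylate | COC(=O)C1C(C)=C(C(=O)OC)C(=O)C(C(=O)OC)C1(C)C
F3 | step 6 | [(1Z,4S)-4-{[tert-butyl(dimethyl)silyl]oxy}-2,6,6-trimethylcyclohex-2-en-1-ylidene]methyl trifluoromethanesulfonate | CC1=C[C@@H](O[Si](C)(C)C(C)(C)C)CC(C)(C)/C1=C/OS(=O)(=O)C(F)(F)F
F4 | step 6 | (2E)-4-[(1Z,4S)-4-{[tert-butyl(dimethyl)silyl]oxy}-2,6,6-trimethylcyclohex-2-en-1-ylidene]-2-methylbut-2-enal | CC1=C[C@@H](O[Si](C)(C)C(C)(C)C)CC(C)(C)/C1=C/C=C(C)/C=O
F5 | step 7 | (2E)-4-[(1E,4S)-4-{[tert-butyl(dimethyl)silyl]oxy}-2,6,6-trimethylcyclohex-2-en-1-ylidene]-2-methylbut-2-en-1-ol | CC1=C[C@@H](O[Si](C)(C)C(C)(C)C)CC(C)(C)\C1=C/C=C(C)/CO
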